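All runs are calculated for substances that don't exist, noise included.

In a one-step world a disturbance dies with a single half-life, so the count of half-lives in the time asked, n = t/h, says how far a flask has gone, and I try that count on this flask, the noon run followed on.

in all of them: starting material 0.10 M

| run | partner | protic impurity | remark | time |
|---|---|---|---|---|
| noon | 3 equiv | 0.030 M | the very flask that is asked about, followed so far |  |
| flask | 3.00 equiv | 0.0300 M |  | 4.0 d |

noon run (percent of the starting material charged)

| time / h | target / % | isomer of the product / % |
|---|---|---|
| 1.33 | 16.4 | 36.1 |
| 4.00 | 13.9 | 31.1 |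
| 6.00 | 13.0 | 31.2 |
| 10.0 | 13.4 | 30.9 |
| 15.0 | 13.8 | 31.2 |
| 20.0 | 14.3 | 30.3 |

(each reading ± 0.5 percentage points)

1. ratio of target to isomer of the product at 1.0 min
2. ratio of target to isomer of the product at 80 min
3. ratio of target to isomer of the product at 4.0 d
4. which of target and isomer of the product there is more of at 4.0 d

- a reading or a percentage of target counts all its forms, free or not

In the noon run the sum of target and isomer of the product lies 8.2 percentage points above its level at 10.0 h when read at 1.33 h, and 0.7 points above it at 4.00 h, with a scatter of 0.5 points on each reading. So I read h, the time in which this excess halves, as 0.752 h. For this flask at 4.0 d that gives n = 128, so if the excess goes on halving at that pace, I expect this flask to stand on its plateau.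

One number is not enough: n tells how far, but it gives no level. I take the level from the noon readings from 4.00 h on, whose summed ratio of target to isomer of the product reads 0.442, and I read that as thermodynamic control. A slower step could hide behind n, but target moves 0.4 points from 4.00 h to 20.0 h, so I hold it flat and commit to that ratio at 4.0 d, with the isomer of the product ahead. At 80 min I take the reading, 0.454. At 1.0 min the count is 0.0222, less than one half-life, so I carry no plateau back and give no number.

The forecast says 0.45, 0.45 and 0.75, with isomer of the product ahead, expecting “a slow drift toward a thermodynamic sink favouring target”.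

This flask gives 4.96, 0.450 and 0.448, with isomer of the product ahead at 30.9 % against 13.8 % of target. Target in this flask stands at 13.8 % after 0.400 d and at 13.8 % after 40.0 d. Counted in h, the ratio is 4.96 at 0.0222 half-lives and 0.450 at 1.77.

    starting material + partner ⇌ isomer of the product (K = 6.70 M⁻¹, k = 0.00222 M⁻¹ s⁻¹)
    starting material + partner ⇌ target (K = 3.00 M⁻¹, k = 0.0124 M⁻¹ s⁻¹)
    partner ⇌ dormant form (K = 1.70, k = 1.96 × 10⁻⁴ s⁻¹)
    crystals ⇌ target, rate k4*(cs4 - [target]) while solid is left; crystals form when [target] > cs4 (solubility = 0.0640 M, k = 0.0502 s⁻¹)
    partner + protic impurity → quenched reagent (k = 0.0604 M⁻¹ s⁻¹)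

For the neighbour with 0.750 equiv of partner, taking h over from the noon run as an assumption, I count the same 128 half-lives and expect the plateau ratio 0.442. That flask gives 0.448, with target at 3.37 % and starting material at 89.1 %.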